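The synthesis rests on the sp3–sp2 bond C8′–C9′ of the side chain (numbered outward from chromene C2), which flanks the E-trisubstituted C7′=C8′ double bond. It is made by a Zweifel olefination that joins the C31 homoallylic pinacol boronate 21 to the alkenyllithium from the Z-2-iodoalkene 12, which already carries the (R)-2H-chromene ring. Iodine-induced 1,2-migration of the alkyl group from boron to C8′ and anti elimination forge the bond and invert the double bond from Z to E in one operation, so the precursor is built with the opposite geometry on purpose. The chromene stereocentre comes from a palladium-catalysed asymmetric O-allylation and ring-closing metathesis.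

Key step: step 17

Assumption: with the E-carbonate 8 the (R,R)-ligand is taken to give the R ether 9; should the sense of induction be opposite, the (S,S)-ligand is used and nothing else changes.
Remark: the epoxide carbon formed in step 4 is racemic, so 7 and 8 are racemates and 9 and 10 are mixtures of epimers at this remote centre (left unspecified in the SMILES); it is excised in step 8.
Remark: 2H-chromenes can racemise by photochemical electrocyclic ring opening and re-closure, so 10, 11, 12, 25 and 26 are handled with exclusion of light.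

Step 1
Reactants: 1 2,3-dimethylhydroquinone
Product: 2 2,3-dimethyl-4-(triisopropylsilyloxy)phenol
Conditions: TIPSCl (0.45 equiv), imidazole, DMF, 0 °C to rt; excess diol recovered
Reagents that add atoms: triisopropylsilyl chloride, CC(C)[Si](Cl)(C(C)C)C(C)C
Why: Silylation of one of two symmetry-equivalent phenols, with the diol in excess to keep bis-silylation low (statistical monoprotection).

Step 2
Reactants: 2 2,3-dimethyl-4-(triisopropylsilyloxy)phenol
Product: 3 2-hydroxy-3,4-dimethyl-5-(triisopropylsilyloxy)benzaldehyde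
Conditions: MgCl2, Et3N, (CH2O)n, MeCN, reflux
Reagents that add atoms: paraformaldehyde (as formaldehyde), C=O
Why: Magnesium-mediated ortho-formylation (Casiraghi–Skattebøl type), in which the magnesium phenoxide delivers formaldehyde to the only free ortho position and a second formaldehyde oxidises the benzylic alkoxide by hydride transfer.

Step 3
Reactants: 3 2-hydroxy-3,4-dimethyl-5-(triisopropylsilyloxy)benzaldehyde
Product: 4 2,3-dimethyl-4-(triisopropylsilyloxy)-6-vinylphenol
Conditions: Ph3PCH3Br (2.5 equiv), KOt-Bu (2.5 equiv), THF, 0 °C to rt; used promptly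
Reagents that add atoms: methyltriphenylphosphonium bromide, C[P+](c1ccccc1)(c1ccccc1)c1ccccc1.[Br-]
Why: Wittig methylenation of the salicylaldehyde as its phenoxide, the excess ylide covering the acidic phenol.

Step 4
Reactants: 5 (2E,6E)-farnesyl acetate
Product: 7 (2E,6E)-10,11-epoxy-3,7,11-trimethyldodeca-2,6-dien-1-ol, via bromohydrin 6 (not isolated)
Conditions: NBS, THF/H2O, 0 °C; then K2CO3, MeOH, rt
Reagents that add atoms: water, O
Why: Terminal-selective bromohydrin formation with NBS in aqueous THF (the internal alkenes are shielded in the coiled chain), after which base closes the epoxide and methanolyses the acetate; the new centre is racemic and is removed in step 8.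

Step 5
Reactants: 7 (2E,6E)-10,11-epoxy-3,7,11-trimethyldodeca-2,6-dien-1-ol
Product: 8 (2E,6E)-10,11-epoxy-3,7,11-trimethyldodeca-2,6-dien-1-yl methyl carbonate
Conditions: ClCO2Me, pyridine, CH2Cl2, 0 °C
Reagents that add atoms: methyl chloroformate, COC(Cl)=O
Why: Acylation of the primary allylic alcohol with a chloroformate, to which the epoxide is inert at 0 °C.

Step 6
Reactants: 4 2,3-dimethyl-4-(triisopropylsilyloxy)-6-vinylphenol; 8 (2E,6E)-10,11-epoxy-3,7,11-trimethyldodeca-2,6-dien-1-yl methyl carbonate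
Product: 9 1-{[(3R,6E)-10,11-epoxy-3,7,11-trimethyldodeca-1,6-dien-3-yl]oxy}-2,3-dimethyl-4-(triisopropylsilyloxy)-6-vinylbenzene
Conditions: Pd2(dba)3·CHCl3 (1.5 mol%), N,N′-[(1R,2R)-cyclohexane-1,2-diyl]bis[2-(diphenylphosphino)benzamide] (4.5 mol%), CH2Cl2, rt
Reagents that add atoms: none
Why: Tsuji–Trost asymmetric allylic O-alkylation, in which zerovalent palladium ionises the carbonate to a π-allyl complex, the liberated methoxide deprotonates phenol 4, and the phenoxide attacks the more substituted allyl terminus inside the chiral pocket of the ligand, which sets the tertiary ether stereocentre as R.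

Step 7
Reactants: 9 1-{[(3R,6E)-10,11-epoxy-3,7,11-trimethyldodeca-1,6-dien-3-yl]oxy}-2,3-dimethyl-4-(triisopropylsilyloxy)-6-vinylbenzene
Product: 10 (2R)-2-[(3E)-7,8-epoxy-4,8-dimethylnon-3-en-1-yl]-2,7,8-trimethyl-6-(triisopropylsilyloxy)-2H-chromene
Conditions: second-generation Grubbs catalyst RuCl2(=CHPh)(H2IMes)(PCy3) (5 mol%), CH2Cl2 (5 mM), 40 °C, dark
Reagents that add atoms: none
Why: Ring-closing metathesis of the two terminal alkenes should give the six-membered 2H-chromene with loss of ethylene, the trisubstituted chain alkene reacting far more slowly and the quaternary stereocentre staying untouched.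

Step 8
Reactants: 10 (2R)-2-[(3E)-7,8-epoxy-4,8-dimethylnon-3-en-1-yl]-2,7,8-trimethyl-6-(triisopropylsilyloxy)-2H-chromene
Product: 11 (4E)-4-methyl-7-[(2R)-2,7,8-trimethyl-6-(triisopropylsilyloxy)-2H-chromen-2-yl]hept-4-enal
Conditions: H5IO6, THF/Et2O, 0 °C, short reaction time
Reagents that add atoms: none
Why: Periodic acid hydrolyses the trisubstituted epoxide to the diol and cleaves it in the same pot to the aldehyde and acetone (glycol cleavage), which the aryl silyl ether and the chromene should tolerate.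

Step 9
Reactants: 11 (4E)-4-methyl-7-[(2R)-2,7,8-trimethyl-6-(triisopropylsilyloxy)-2H-chromen-2-yl]hept-4-enal
Product: 12 (2R)-2-[(3E,7Z)-8-iodo-4-methylnona-3,7-dien-1-yl]-2,7,8-trimethyl-6-(triisopropylsilyloxy)-2H-chromene
Conditions: EtPPh3I, n-BuLi, THF, rt; I2, −78 °C; NaHMDS, −20 °C; then 11, −78 to −20 °C
Reagents that add atoms: ethyltriphenylphosphonium iodide, CC[P+](c1ccccc1)(c1ccccc1)c1ccccc1.[I-]; iodine, II
Why: Stork–Zhao-type Wittig olefination with the α-iodo ylide, which under kinetic control should give the Z-2-iodoalkene with iodine cis to the chain.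

Step 10
Reactants: 13 (2E,6E)-farnesyl bromide
Product: 14 (2E,6E)-farnesyl phenyl sulfone
Conditions: PhSO2Na, DMF, rt
Reagents that add atoms: sodium benzenesulfinate, [Na+].[O-]S(=O)c1ccccc1
Why: SN2 S-alkylation of the sulfinate by the primary allylic bromide with retention of the E geometry.

Step 11
Reactants: 5 (2E,6E)-farnesyl acetate
Product: 15 (2E,6E,10E)-12-hydroxy-3,7,11-trimethyldodeca-2,6,10-trien-1-yl acetate
Conditions: SeO2 (0.3 equiv), t-BuOOH, salicylic acid (cat.), CH2Cl2, 0 °C to rt, stopped at partial conversion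
Reagents that add atoms: tert-butyl hydroperoxide, CC(C)(C)OO; selenium dioxide (oxygen relay), O=[Se]=O
Why: Selenium dioxide-catalysed allylic oxidation (ene reaction, then [2,3]-sigmatropic shift), selective for the E-methyl group of the terminal, most electron-rich double bond.

Step 12
Reactants: 15 (2E,6E,10E)-12-hydroxy-3,7,11-trimethyldodeca-2,6,10-trien-1-yl acetate
Product: 16 (2E,6E,10E)-12-bromo-3,7,11-trimethyldodeca-2,6,10-trien-1-yl acetate
Conditions: CBr4, PPh3, CH2Cl2, 0 °C
Reagents that add atoms: carbon tetrabromide, BrC(Br)(Br)Br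
Why: Appel bromination of the primary allylic alcohol under neutral conditions, without allylic transposition.

Step 13
Reactants: 14 (2E,6E)-farnesyl phenyl sulfone; 16 (2E,6E,10E)-12-bromo-3,7,11-trimethyldodeca-2,6,10-trien-1-yl acetate
Product: 18 (2E,6E,10E,14E,18E)-3,7,11,15,19,23-hexamethyl-13-(phenylsulfonyl)tetracosa-2,6,10,14,18,22-hexaen-1-yl acetate, via lithiated sulfone 17 (not isolated)
Conditions: n-BuLi, THF/DMPU, −78 °C; then 16, −78 to −40 °C
Reagents that add atoms: none
Why: Julia-type sulfone alkylation, in which the sulfonyl-stabilised allylic anion reacts at its α-carbon with the primary allylic bromide by SN2 and joins the two C15 units head to tail without touching a double bond.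

Step 14
Reactants: 18 (2E,6E,10E,14E,18E)-3,7,11,15,19,23-hexamethyl-13-(phenylsulfonyl)tetracosa-2,6,10,14,18,22-hexaen-1-yl acetate
Product: 19 (2E,6E,10E,14E,18E)-3,7,11,15,19,23-hexamethyltetracosa-2,6,10,14,18,22-hexaen-1-ol
Conditions: LiEt3BH (5 equiv), THF, 0 °C; then Pd(dppp)Cl2 (5 mol%), 0 °C to rt
Reagents that add atoms: none
Why: The hydride first cleaves the acetate, then palladium-catalysed reductive desulfonylation through a π-allyl complex delivers hydride to the less substituted terminus, so position and E geometry of the double bond are kept.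

Step 15
Reactants: 19 (2E,6E,10E,14E,18E)-3,7,11,15,19,23-hexamethyltetracosa-2,6,10,14,18,22-hexaen-1-ol
Product: 20 (2E,6E,10E,14E,18E)-1-bromo-3,7,11,15,19,23-hexamethyltetracosa-2,6,10,14,18,22-hexaene
Conditions: PBr3, Et2O, 0 °C; used crude
Reagents that add atoms: phosphorus tribromide, BrP(Br)Br
Why: SN2 bromination of the primary allylic alcohol at low temperature, which leaves the E geometry intact.

Step 16
Reactants: 20 (2E,6E,10E,14E,18E)-1-bromo-3,7,11,15,19,23-hexamethyltetracosa-2,6,10,14,18,22-hexaene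
Product: 21 2-[(3E,7E,11E,15E,19E)-4,8,12,16,20,24-hexamethylpentacosa-3,7,11,15,19,23-hexaen-1-yl]-4,4,5,5-tetramethyl-1,3,2-dioxaborolane
Conditions: CH2(Bpin)2, NaOt-Bu, THF, rt; bromide added last
Reagents that add atoms: bis(4,4,5,5-tetramethyl-1,3,2-dioxaborolan-2-yl)methane, CC1(C)OB(CB2OC(C)(C)C(C)(C)O2)OC1(C)C
Why: Alkoxide-promoted deborylative alkylation of the geminal bis(boronate), in which tert-butoxide removes one boryl group and the α-boryl carbanion displaces the primary allylic bromide by SN2 to give the one-carbon-extended homoallylic boronate.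

Step 17
Reactants: 12 (2R)-2-[(3E,7Z)-8-iodo-4-methylnona-3,7-dien-1-yl]-2,7,8-trimethyl-6-(triisopropylsilyloxy)-2H-chromene; 21 2-[(3E,7E,11E,15E,19E)-4,8,12,16,20,24-hexamethylpentacosa-3,7,11,15,19,23-hexaen-1-yl]-4,4,5,5-tetramethyl-1,3,2-dioxaborolane
Product: 25 plastochromenol-8 triisopropylsilyl ether, via alkenyllithium 22 (not isolated), via lithium boronate complex 23 (not isolated), via β-iodoalkylboronic ester 24 (not isolated)
Conditions: 12, t-BuLi (2 equiv), Et2O, −78 °C; 21, THF, −78 to 0 °C; I2 (1.1 equiv), THF, −78 °C; NaOMe, MeOH, −78 °C to rt; Na2S2O3 work-up; dark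
Reagents that add atoms: none
Why: Iodine–lithium exchange turns 12 with retention into the configurationally stable alkenyllithium 22, which adds to the boron atom of 21 to give the boronate complex 23; iodine then attacks its electron-rich alkenyl π bond, the homoallylic CH2 group (C9′) migrates from boron to C8′ anti to the breaking C–I bond to give 24, and methoxide induces anti elimination of boron and iodide. The closest known reaction type is the Zweifel olefination of alkenyllithiums with alkyl pinacol boronic esters, a transition-metal-free 1,2-metallate rearrangement. No ring is closed and no stereocentre survives in the product, the two stereocentres of 24 being transient. The one stereochemical element made, the C7′=C8′ geometry, is controlled by the Z geometry of 12 together with the two anti events, which place C9′ trans to C6′ and so give the E alkene by net inversion. The step needs iodine to choose the boronate alkene over the eight other trisubstituted double bonds and the chromene C3=C4 bond, which the negative charge of 23, one equivalent of iodine and −78 °C should secure, and it needs carbon instead of pinacol oxygen to migrate, which is the normal course for pinacol boronates. The silyl ether, the arene and the stereocentre at C2 should be untouched by t-BuLi at −78 °C and by methoxide.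

Step 18
Reactants: 25 plastochromenol-8 triisopropylsilyl ether
Product: 26 plastochromenol-8
Conditions: TBAF, AcOH, THF, 0 °C, argon, dark
Reagents that add atoms: none
Why: Fluoride cleavage of the aryl silyl ether, with acetic acid buffering the phenoxide of the air-sensitive chromenol.

Compound list
1 | 2,3-dimethylbenzene-1,4-diol (2,3-dimethylhydroquinone) | Cc1c(O)ccc(O)c1C | starting material
2 | 2,3-dimethyl-4-(triisopropylsilyloxy)phenol | Cc1c(O)ccc(O[Si](C(C)C)(C(C)C)C(C)C)c1C | intermediate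
3 | 2-hydroxy-3,4-dimethyl-5-(triisopropylsilyloxy)benzaldehyde | O=Cc1cc(O[Si](C(C)C)(C(C)C)C(C)C)c(C)c(C)c1O | intermediate
4 | 2,3-dimethyl-4-(triisopropylsilyloxy)-6-vinylphenol | C=Cc1cc(O[Si](C(C)C)(C(C)C)C(C)C)c(C)c(C)c1O | intermediate
5 | (2E,6E)-farnesyl acetate | CC(C)=CCC/C(C)=C/CC/C(C)=C/COC(C)=O | starting material
6 | (2E,6E)-10-bromo-11-hydroxy-3,7,11-trimethyldodeca-2,6-dien-1-yl acetate (racemic bromohydrin) | CC(=O)OC/C=C(C)/CC/C=C(C)/CCC(Br)C(C)(C)O | intermediate
7 | (2E,6E)-10,11-epoxy-3,7,11-trimethyldodeca-2,6-dien-1-ol (racemic at C10) | CC1(C)OC1CC/C(C)=C/CC/C(C)=C/CO | intermediate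
8 | (2E,6E)-10,11-epoxy-3,7,11-trimethyldodeca-2,6-dien-1-yl methyl carbonate | CC1(C)OC1CC/C(C)=C/CC/C(C)=C/COC(=O)OC | intermediate
9 | 1-{[(3R,6E)-10,11-epoxy-3,7,11-trimethyldodeca-1,6-dien-3-yl]oxy}-2,3-dimethyl-4-(triisopropylsilyloxy)-6-vinylbenzene | C=C[C@@](C)(CC/C=C(C)/CCC1OC1(C)C)Oc1c(C=C)cc(O[Si](C(C)C)(C(C)C)C(C)C)c(C)c1C | intermediate
10 | (2R)-2-[(3E)-7,8-epoxy-4,8-dimethylnon-3-en-1-yl]-2,7,8-trimethyl-6-(triisopropylsilyloxy)-2H-chromene | CC1(C)OC1CC/C(C)=C/CC[C@]2(C)C=Cc3cc(O[Si](C(C)C)(C(C)C)C(C)C)c(C)c(C)c3O2 | intermediate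
11 | (4E)-4-methyl-7-[(2R)-2,7,8-trimethyl-6-(triisopropylsilyloxy)-2H-chromen-2-yl]hept-4-enal | O=CCC/C(C)=C/CC[C@]1(C)C=Cc2cc(O[Si](C(C)C)(C(C)C)C(C)C)c(C)c(C)c2O1 | intermediate
12 | (2R)-2-[(3E,7Z)-8-iodo-4-methylnona-3,7-dien-1-yl]-2,7,8-trimethyl-6-(triisopropylsilyloxy)-2H-chromene | C/C(I)=C/CC/C(C)=C/CC[C@]1(C)C=Cc2cc(O[Si](C(C)C)(C(C)C)C(C)C)c(C)c(C)c2O1 | intermediate
13 | (2E,6E)-farnesyl bromide | CC(C)=CCC/C(C)=C/CC/C(C)=C/CBr | starting material
14 | (2E,6E)-farnesyl phenyl sulfone | CC(C)=CCC/C(C)=C/CC/C(C)=C/CS(=O)(=O)c1ccccc1 | intermediate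
15 | (2E,6E,10E)-12-hydroxy-3,7,11-trimethyldodeca-2,6,10-trien-1-yl acetate | CC(=O)OC/C=C(C)/CC/C=C(C)/CC/C=C(C)/CO | intermediate
16 | (2E,6E,10E)-12-bromo-3,7,11-trimethyldodeca-2,6,10-trien-1-yl acetate | CC(=O)OC/C=C(C)/CC/C=C(C)/CC/C=C(C)/CBr | intermediate
17 | α-lithiated (2E,6E)-farnesyl phenyl sulfone | CC(C)=CCC/C(C)=C/CC/C(C)=C/C([Li])S(=O)(=O)c1ccccc1 | intermediate
18 | (2E,6E,10E,14E,18E)-3,7,11,15,19,23-hexamethyl-13-(phenylsulfonyl)tetracosa-2,6,10,14,18,22-hexaen-1-yl acetate (racemic at C13) | CC(C)=CCC/C(C)=C/CC/C(C)=C/C(C/C(C)=C/CC/C(C)=C/CC/C(C)=C/COC(C)=O)S(=O)(=O)c1ccccc1 | intermediate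
19 | (2E,6E,10E,14E,18E)-3,7,11,15,19,23-hexamethyltetracosa-2,6,10,14,18,22-hexaen-1-ol (all-E hexaprenol) | CC(C)=CCC/C(C)=C/CC/C(C)=C/CC/C(C)=C/CC/C(C)=C/CC/C(C)=C/CO | intermediate
20 | (2E,6E,10E,14E,18E)-1-bromo-3,7,11,15,19,23-hexamethyltetracosa-2,6,10,14,18,22-hexaene (all-E hexaprenyl bromide) | CC(C)=CCC/C(C)=C/CC/C(C)=C/CC/C(C)=C/CC/C(C)=C/CC/C(C)=C/CBr | intermediate
21 | 2-[(3E,7E,11E,15E,19E)-4,8,12,16,20,24-hexamethylpentacosa-3,7,11,15,19,23-hexaen-1-yl]-4,4,5,5-tetramethyl-1,3,2-dioxaborolane | CC(C)=CCC/C(C)=C/CC/C(C)=C/CC/C(C)=C/CC/C(C)=C/CC/C(C)=C/CCB1OC(C)(C)C(C)(C)O1 | intermediate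
22 | alkenyllithium from 12 (lithium in place of iodine, cis to the chain) | C/C([Li])=C/CC/C(C)=C/CC[C@]1(C)C=Cc2cc(O[Si](C(C)C)(C(C)C)C(C)C)c(C)c(C)c2O1 | intermediate
23 | lithium boronate complex of 21 and 22 (boron cis to C6′) | [Li+].CC(C)=CCC/C(C)=C/CC/C(C)=C/CC/C(C)=C/CC/C(C)=C/CC/C(C)=C/CC[B-]1(OC(C)(C)C(C)(C)O1)/C(C)=C\CC/C(C)=C/CC[C@]2(C)C=Cc3cc(O[Si](C(C)C)(C(C)C)C(C)C)c(C)c(C)c3O2 | intermediate
24 | β-iodoalkylboronic ester (C8′ carries methyl, C9′ and boron; C7′ carries iodine; one relative configuration at C7′/C8′, both faces, centres left unspecified) | CC(C)=CCC/C(C)=C/CC/C(C)=C/CC/C(C)=C/CC/C(C)=C/CC/C(C)=C/CCC(C)(B1OC(C)(C)C(C)(C)O1)C(I)CC/C(C)=C/CC[C@]2(C)C=Cc3cc(O[Si](C(C)C)(C(C)C)C(C)C)c(C)c(C)c3O2 | intermediate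
25 | plastochromenol-8 triisopropylsilyl ether | CC(C)=CCC/C(C)=C/CC/C(C)=C/CC/C(C)=C/CC/C(C)=C/CC/C(C)=C/CC/C(C)=C/CC/C(C)=C/CC[C@]1(C)C=Cc2cc(O[Si](C(C)C)(C(C)C)C(C)C)c(C)c(C)c2O1 | intermediate
26 | plastochromenol-8, (2R)-2,7,8-trimethyl-2-(all-E-octaprenylmethyl... C40 chain)-2H-chromen-6-ol | CC(C)=CCC/C(C)=C/CC/C(C)=C/CC/C(C)=C/CC/C(C)=C/CC/C(C)=C/CC/C(C)=C/CC/C(C)=C/CC[C@]1(C)C=Cc2cc(O)c(C)c(C)c2O1 | target

Total step count: 18. Longest linear sequence: 9 steps (steps 1, 2, 3, 6, 7, 8, 9, 17, 18).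

Steps most likely to fail

1. Step 17 (key step). Iodine may also add to the polyene (iodination or iodo-etherification), boronate formation between two large fragments may be incomplete, or a syn elimination pathway may erode the Z-to-E inversion. The fallback sets out from 11 and returns at 25; it replaces inversion by a coupling with retention. Aldehyde 11 would be homologated with dimethyl (1-diazo-2-oxopropyl)phosphonate (K2CO3, MeOH) to the terminal alkyne F1 and methylated (n-BuLi, MeI) to the 2-alkyne F2. Hydrozirconation with Cp2Zr(H)Cl (slight excess, equilibration to zirconium on the methyl-bearing carbon) and iodinolysis would give the E-2-iodoalkene F3. A B-alkyl Suzuki–Miyaura coupling of F3 with 21 (Pd(OAc)2, SPhos, K3PO4, THF/H2O, 60 °C) would then give 25 with retention.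

2. Step 6. The hindered 2,6-disubstituted phenoxide may attack the primary allyl terminus, palladium may re-ionise the product and erode the enantiomeric purity, or facial discrimination may be insufficient. The fallback sets out from 2 and returns at 10; it makes the chromene racemic and resolves it. Commercial (E)-geranylacetone would be converted as in step 4 (NBS, aqueous THF; K2CO3, MeOH) via the bromohydrin F4 into the epoxy ketone F5, to which ethynylmagnesium bromide adds to give the racemic tertiary propargylic alcohol F6. Its trifluoroacetate F7, made in the flask (TFAA, DBU, MeCN, 0 °C), would alkylate phenol 2 under CuCl2 catalysis to the aryl propargyl ether F8. Heating (xylene, 140 °C) would trigger aromatic propargyl Claisen rearrangement, 1,5-hydrogen shift and oxa-6π electrocyclisation to the racemic chromene F9, from which 10 is separated by preparative HPLC on a chiral stationary phase.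

3. Step 9. The iodo-ylide olefination may stall at low conversion or give poor Z/E selectivity, and any E iodide would be carried into the Z alkene in step 17. The fallback sets out from 11 and returns at 22. Corey–Fuchs dibromo-olefination of 11 (CBr4, PPh3, CH2Cl2, 0 °C) would give the 1,1-dibromoalkene F10. A palladium-catalysed, trans-selective Negishi-type monomethylation (MeZnCl, Pd(DPEphos)Cl2, THF) would replace the less hindered bromine trans to the chain and give the Z-2-bromoalkene F11. Bromine–lithium exchange with t-BuLi then gives the same alkenyllithium 22 for step 17.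

Further compounds
F1 | step 17 | (2R)-2-[(3E)-4-methyloct-3-en-7-yn-1-yl]-2,7,8-trimethyl-6-(triisopropylsilyloxy)-2H-chromene | C#CCC/C(C)=C/CC[C@]1(C)C=Cc2cc(O[Si](C(C)C)(C(C)C)C(C)C)c(C)c(C)c2O1
F2 | step 17 | (2R)-2-[(3E)-4-methylnon-3-en-7-yn-1-yl]-2,7,8-trimethyl-6-(triisopropylsilyloxy)-2H-chromene | CC#CCC/C(C)=C/CC[C@]1(C)C=Cc2cc(O[Si](C(C)C)(C(C)C)C(C)C)c(C)c(C)c2O1
F3 | step 17 | (2R)-2-[(3E,7E)-8-iodo-4-methylnona-3,7-dien-1-yl]-2,7,8-trimethyl-6-(triisopropylsilyloxy)-2H-chromene | C/C(I)=C\CC/C(C)=C/CC[C@]1(C)C=Cc2cc(O[Si](C(C)C)(C(C)C)C(C)C)c(C)c(C)c2O1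
F4 | step 6 | (5E)-9-bromo-10-hydroxy-6,10-dimethylundec-5-en-2-one (racemic bromohydrin) | CC(=O)CC/C=C(C)/CCC(Br)C(C)(C)O
F5 | step 6 | (5E)-9,10-epoxy-6,10-dimethylundec-5-en-2-one (racemic) | CC(=O)CC/C=C(C)/CCC1OC1(C)C
F6 | step 6 | (6E)-10,11-epoxy-3,7,11-trimethyldodec-6-en-1-yn-3-ol (racemic at C3) | C#CC(C)(O)CC/C=C(C)/CCC1OC1(C)C
F7 | step 6 | (6E)-10,11-epoxy-3,7,11-trimethyldodec-6-en-1-yn-3-yl trifluoroacetate | C#CC(C)(CC/C=C(C)/CCC1OC1(C)C)OC(=O)C(F)(F)F
F8 | step 6 | 1-{[(6E)-10,11-epoxy-3,7,11-trimethyldodec-6-en-1-yn-3-yl]oxy}-2,3-dimethyl-4-(triisopropylsilyloxy)benzene (racemic at the ether carbon) | C#CC(C)(CC/C=C(C)/CCC1OC1(C)C)Oc1ccc(O[Si](C(C)C)(C(C)C)C(C)C)c(C)c1C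
F9 | step 6 | racemic 2-[(3E)-7,8-epoxy-4,8-dimethylnon-3-en-1-yl]-2,7,8-trimethyl-6-(triisopropylsilyloxy)-2H-chromene | CC1(C)OC1CC/C(C)=C/CCC2(C)C=Cc3cc(O[Si](C(C)C)(C(C)C)C(C)C)c(C)c(C)c3O2
F10 | step 9 | (2R)-2-[(3E)-8,8-dibromo-4-methylocta-3,7-dien-1-yl]-2,7,8-trimethyl-6-(triisopropylsilyloxy)-2H-chromene | BrC(Br)=CCC/C(C)=C/CC[C@]1(C)C=Cc2cc(O[Si](C(C)C)(C(C)C)C(C)C)c(C)c(C)c2O1
F11 | step 9 | (2R)-2-[(3E,7Z)-8-bromo-4-methylnona-3,7-dien-1-yl]-2,7,8-trimethyl-6-(triisopropylsilyloxy)-2H-chromene | C/C(Br)=C/CC/C(C)=C/CC[C@]1(C)C=Cc2cc(O[Si](C(C)C)(C(C)C)C(C)C)c(C)c(C)c2O1
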